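**Retrosynthetic overview**
- Last operation, one flask: Sonogashira coupling (C10–C11), lactonisation of the C19 carboxylate onto C11 (the closure presumed in the biosynthesis of the 19,11-olide) and Stille coupling (C8–C9) unite a polyenyne alkyne, (E)-2,3-dibromoacrylic acid and a triol vinylstannane.
- Triol ring: hydroxyl-directed 5,6-epoxidation of an ent-3-hydroxy enyne ring, then hydration at C5 (epoxidase / epoxide-hydrolase logic); its carbinol comes from (4R,6R)-actinol by Mitsunobu inversion.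
- Polyenyne: a symmetric C14 tetraene-diyne (double Wittig of a C6 enynyl phosphonium salt with glyoxal) is desymmetrised by Sonogashira coupling with the actinol-derived enol triflate.
- Ring order: both carbocycles are bought as actinol; the oxirane is formed and opened on the West fragment; the butenolide is formed last, on the complete polyene chain.

Assumption: the SMILES is taken as drawn, i.e. (3R,5S,6S) in the trihydroxy ring and (3'R) in the acetylenic ring (carotenoid numbering, used below for atom labels), all chain double bonds E and the ylidenebutenolide Z.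

**Route**

Step 1
Reactants: 1 (2E)-3-methylpent-2-en-4-yn-1-ol
Product: 2 tributyl[(2E)-3-methylpent-2-en-4-yn-1-yl]phosphonium bromide
Conditions: n-Bu3P·HBr (preformed salt, 1.05 equiv), CHCl3, 50 °C
Reagents that add atoms: tributylphosphine hydrobromide, CCCC[PH+](CCCC)CCCC.[Br-]
Why: Phosphonium salt formation from an allylic alcohol with a phosphine hydrobromide (protonation, loss of water, attack of phosphorus at the primary terminus) keeps the E enyne geometry and prepares a Wittig reagent.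

Step 2
Reactants: 2 tributyl[(2E)-3-methylpent-2-en-4-yn-1-yl]phosphonium bromide (2.1 equiv); 3 glyoxal (40% aqueous solution, 1.0 equiv)
Product: 4 (3E,5E,7E,9E)-3,10-dimethyldodeca-3,5,7,9-tetraene-1,11-diyne
Conditions: NaOH (aq., added slowly), H2O/THF, 0 °C → rt, dark; all-E isomer crystallised
Reagents that add atoms: none
Why: Twofold Wittig olefination of the C2 dialdehyde builds the symmetric C14 chain in one operation, and allylic trialkylphosphonium ylides give E alkenes, so both new disubstituted double bonds are E while the trisubstituted enyne bonds are untouched.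

Step 3
Reactants: 5 (4R,6R)-4-hydroxy-2,2,6-trimethylcyclohexan-1-one ((4R,6R)-actinol)
Product: 8 (4R)-4-hydroxy-2,6,6-trimethylcyclohex-1-en-1-yl trifluoromethanesulfonate, via actinol trimethylsilyl ether 6 (not isolated), via silyl-protected enol triflate 7 (not isolated)
Conditions: (Me3Si)2NH (0.6 equiv), I2 (1 mol%), CH2Cl2, rt, evaporate; KN(SiMe3)2, THF, −78 °C; PhNTf2, −78 → 0 °C; 1 M HCl, THF, 0 °C
Reagents that add atoms: N-phenylbis(trifluoromethanesulfonimide), O=S(=O)(N(c1ccccc1)S(=O)(=O)C(F)(F)F)C(F)(F)F; hexamethyldisilazane, C[Si](C)(C)N[Si](C)(C)C (its silyl group is carried only by 6 and 7)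
Why: The ketone has a single enolisable position, so enolate O-triflation under transient silyl protection gives the tetrasubstituted enol triflate regiospecifically; the carbinol centre is untouched and the methyl-bearing centre becomes sp2.

Step 4
Reactants: 8 (4R)-4-hydroxy-2,6,6-trimethylcyclohex-1-en-1-yl trifluoromethanesulfonate; 4 (3E,5E,7E,9E)-3,10-dimethyldodeca-3,5,7,9-tetraene-1,11-diyne (3 equiv)
Product: 9 (1R)-4-[(3E,5E,7E,9E)-3,10-dimethyldodeca-3,5,7,9-tetraene-1,11-diyn-1-yl]-3,5,5-trimethylcyclohex-3-en-1-ol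
Conditions: Pd(PPh3)4 (5 mol%), CuI (10 mol%), i-Pr2NH, THF, 45 °C, degassed, dark
Reagents that add atoms: none
Why: Sonogashira coupling of the enol triflate with one terminus of the symmetric diyne (excess diyne suppresses double coupling and is recovered) installs the 7',8'-alkyne without touching any stereocentre or alkene geometry.

Step 5
Reactants: 5 (4R,6R)-4-hydroxy-2,2,6-trimethylcyclohexan-1-one
Product: 10 (1S,5R)-3,3,5-trimethyl-4-oxocyclohexyl benzoate
Conditions: PhCO2H, PPh3, DIAD, THF, 0 °C → rt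
Reagents that add atoms: benzoic acid, OC(=O)c1ccccc1
Why: Mitsunobu esterification inverts the secondary carbinol (SN2 on the alkoxyphosphonium), turning the (4R) centre of actinol into the (S) centre needed for the trihydroxy ring, and the benzoate protects the oxygen.

Step 6
Reactants: 10 (1S,5R)-3,3,5-trimethyl-4-oxocyclohexyl benzoate
Product: 11 (1S)-3,5,5-trimethyl-4-{[(trifluoromethyl)sulfonyl]oxy}cyclohex-3-en-1-yl benzoate
Conditions: KN(SiMe3)2, THF, −78 °C; PhNTf2, −78 → 0 °C; cold 1 M HCl quench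
Reagents that add atoms: N-phenylbis(trifluoromethanesulfonimide), O=S(=O)(N(c1ccccc1)S(=O)(=O)C(F)(F)F)C(F)(F)F
Why: Enolate O-triflation at the only enolisable position gives the enol triflate; the benzoate has no α-hydrogen and survives the hindered amide base at low temperature, and the inverted carbinol centre is untouched.

Step 7
Reactants: 11 (1S)-3,5,5-trimethyl-4-{[(trifluoromethyl)sulfonyl]oxy}cyclohex-3-en-1-yl benzoate; 12 ethynyl(trimethyl)silane
Product: 14 (1S)-4-ethynyl-3,5,5-trimethylcyclohex-3-en-1-ol, via silylalkyne benzoate 13 (not isolated)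
Conditions: Pd(PPh3)4 (5 mol%), CuI (10 mol%), Et3N, DMF, 50 °C; then MeOH, K2CO3 (0.5 equiv), rt, argon
Reagents that add atoms: none
Why: Sonogashira coupling followed by methanolysis in the same flask removes both the alkynyl silane and the benzoate, freeing the homoallylic alcohol that will direct the epoxidation.

Step 8
Reactants: 14 (1S)-4-ethynyl-3,5,5-trimethylcyclohex-3-en-1-ol
Product: 16 (1R,2S,4R)-1-ethynyl-2,6,6-trimethylcyclohexane-1,2,4-triol, via syn-epoxide 15 (not isolated)
Conditions: VO(acac)2 (5 mol%), t-BuOOH (1.1 equiv, decane), CH2Cl2, 0 → 40 °C; then THF, 0.5 M aq. HClO4, 0 °C → rt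
Reagents that add atoms: tert-butyl hydroperoxide, CC(C)(C)OO; water, O
Why: Hydroxyl-directed epoxidation delivers oxygen to the ring alkene on the face syn to the C3 hydroxyl, and acid-catalysed epoxide hydration (the epoxidase / epoxide-hydrolase sequence) then opens the oxirane with inversion at C5 (tertiary alkyl, less hindered) and not at the neopentyl, propargylic C6, which sets the 5,6-trans-diol with both new centres in the required sense from the single carbinol.

Step 9
Reactants: 16 (1R,2S,4R)-1-ethynyl-2,6,6-trimethylcyclohexane-1,2,4-triol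
Product: 17 (1S,2S,4R)-2,6,6-trimethyl-1-[(E)-2-(tributylstannyl)ethenyl]cyclohexane-1,2,4-triol
Conditions: Bu3SnH (1.2 equiv), PdCl2(PPh3)2 (2 mol%), THF, 0 °C → rt
Reagents that add atoms: tributyltin hydride, CCCC[SnH](CCCC)CCCC
Why: Palladium-catalysed syn-hydrostannation of the terminal tertiary propargylic alcohol places tin on the distal carbon and gives the (E)-vinylstannane; no stereocentre changes (the C1 descriptor changes only because vinyl ranks below the ring carbon).

Step 10
Reactants: 18 prop-2-ynoic acid (propiolic acid)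
Product: 19 (2E)-2,3-dibromoprop-2-enoic acid
Conditions: Br2 (1.0 equiv), CHCl3, 0 °C → rt, dark; recrystallise
Reagents that add atoms: bromine, BrBr
Why: Ionic anti-addition of bromine to the alkyne gives the (E)-dibromide, in which the β-bromine is cis to the carboxyl group as the later lactonisation requires.

Step 11
Reactants: 9 (1R)-4-[(3E,5E,7E,9E)-3,10-dimethyldodeca-3,5,7,9-tetraene-1,11-diyn-1-yl]-3,5,5-trimethylcyclohex-3-en-1-ol (0.95 equiv); 19 (2E)-2,3-dibromoprop-2-enoic acid (1.0 equiv); 17 (1S,2S,4R)-2,6,6-trimethyl-1-[(E)-2-(tributylstannyl)ethenyl]cyclohexane-1,2,4-triol (1.3 equiv)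
Product: 22 (5Z)-5-{(2E,4E,6E,8E)-11-[(4R)-4-hydroxy-2,6,6-trimethylcyclohex-1-en-1-yl]-2,9-dimethylundeca-2,4,6,8-tetraen-10-yn-1-ylidene}-3-{(E)-2-[(1S,2S,4R)-1,2,4-trihydroxy-2,6,6-trimethylcyclohexyl]ethenyl}furan-2(5H)-one, via bromo seco acid 20 (not isolated), via bromobutenolide 21 (not isolated)
Conditions: Pd(PPh3)4 (5 mol%), CuI (10 mol%), Et3N (3 equiv), MeCN/THF, rt, dark, degassed; then 17, Pd2(dba)3 (5 mol%), AsPh3 (40 mol%), DMF, 45 °C
Reagents that add atoms: none
Why: Sonogashira coupling takes place at the more reactive β-bromide, the resulting C19 carboxylate closes onto C11 by metal-promoted 5-exo-dig anti-addition and protodemetalation (the lactonisation presumed in the biosynthesis) to give the Z-ylidenebutenolide directly, and Stille coupling of the remaining α-bromide with 17 completes the skeleton with retention of both alkene geometries and without touching any stereocentre.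

**Compound list**
1 | (2E)-3-methylpent-2-en-4-yn-1-ol | C#C/C(C)=C/CO | starting material
2 | tributyl[(2E)-3-methylpent-2-en-4-yn-1-yl]phosphonium bromide | C#C/C(C)=C/C[P+](CCCC)(CCCC)CCCC.[Br-] | intermediate
3 | glyoxal (ethanedial) | O=CC=O | starting material
4 | (3E,5E,7E,9E)-3,10-dimethyldodeca-3,5,7,9-tetraene-1,11-diyne | C#C/C(C)=C/C=C/C=C/C=C(C)/C#C | intermediate
5 | (4R,6R)-4-hydroxy-2,2,6-trimethylcyclohexan-1-one ((4R,6R)-actinol) | O=C1C(C)(C)C[C@H](O)C[C@H]1C | starting material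
6 | (4R,6R)-2,2,6-trimethyl-4-[(trimethylsilyl)oxy]cyclohexan-1-one | O=C1C(C)(C)C[C@H](O[Si](C)(C)C)C[C@H]1C | intermediate
7 | (4R)-2,6,6-trimethyl-4-[(trimethylsilyl)oxy]cyclohex-1-en-1-yl trifluoromethanesulfonate | CC1=C(OS(=O)(=O)C(F)(F)F)C(C)(C)C[C@H](O[Si](C)(C)C)C1 | intermediate
8 | (4R)-4-hydroxy-2,6,6-trimethylcyclohex-1-en-1-yl trifluoromethanesulfonate | CC1=C(OS(=O)(=O)C(F)(F)F)C(C)(C)C[C@H](O)C1 | intermediate
9 | (1R)-4-[(3E,5E,7E,9E)-3,10-dimethyldodeca-3,5,7,9-tetraene-1,11-diyn-1-yl]-3,5,5-trimethylcyclohex-3-en-1-ol | CC1=C(C#C/C(C)=C/C=C/C=C/C=C(C)/C#C)C(C)(C)C[C@H](O)C1 | intermediate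
10 | (1S,5R)-3,3,5-trimethyl-4-oxocyclohexyl benzoate | O=C1C(C)(C)C[C@@H](OC(=O)c2ccccc2)C[C@H]1C | intermediate
11 | (1S)-3,5,5-trimethyl-4-{[(trifluoromethyl)sulfonyl]oxy}cyclohex-3-en-1-yl benzoate | CC1=C(OS(=O)(=O)C(F)(F)F)C(C)(C)C[C@@H](OC(=O)c2ccccc2)C1 | intermediate
12 | ethynyl(trimethyl)silane | C#C[Si](C)(C)C | starting material
13 | (1S)-3,5,5-trimethyl-4-[(trimethylsilyl)ethynyl]cyclohex-3-en-1-yl benzoate | CC1=C(C#C[Si](C)(C)C)C(C)(C)C[C@@H](OC(=O)c2ccccc2)C1 | intermediate
14 | (1S)-4-ethynyl-3,5,5-trimethylcyclohex-3-en-1-ol | CC1=C(C#C)C(C)(C)C[C@@H](O)C1 | intermediate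
15 | (1R,3R,6R)-6-ethynyl-1,5,5-trimethyl-7-oxabicyclo[4.1.0]heptan-3-ol | C#C[C@]12C(C)(C)C[C@@H](O)C[C@@]1(C)O2 | intermediate
16 | (1R,2S,4R)-1-ethynyl-2,6,6-trimethylcyclohexane-1,2,4-triol | C#C[C@]1(O)C(C)(C)C[C@@H](O)C[C@]1(C)O | intermediate
17 | (1S,2S,4R)-2,6,6-trimethyl-1-[(E)-2-(tributylstannyl)ethenyl]cyclohexane-1,2,4-triol | CCCC[Sn](CCCC)(CCCC)/C=C/[C@]1(O)C(C)(C)C[C@@H](O)C[C@]1(C)O | intermediate
18 | prop-2-ynoic acid (propiolic acid) | C#CC(=O)O | starting material
19 | (2E)-2,3-dibromoprop-2-enoic acid | OC(=O)/C(Br)=C\Br | intermediate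
20 | (2E,6E,8E,10E,12E)-2-bromo-15-[(4R)-4-hydroxy-2,6,6-trimethylcyclohex-1-en-1-yl]-6,13-dimethylpentadeca-2,6,8,10,12-pentaene-4,14-diynoic acid | CC1=C(C#C/C(C)=C/C=C/C=C/C=C(C)/C#C/C=C(/Br)C(O)=O)C(C)(C)C[C@H](O)C1 | intermediate
21 | (5Z)-3-bromo-5-{(2E,4E,6E,8E)-11-[(4R)-4-hydroxy-2,6,6-trimethylcyclohex-1-en-1-yl]-2,9-dimethylundeca-2,4,6,8-tetraen-10-yn-1-ylidene}furan-2(5H)-one | CC1=C(C#C/C(C)=C/C=C/C=C/C=C(C)/C=C2C=C(Br)C(=O)O/2)C(C)(C)C[C@H](O)C1 | intermediate
22 | (5Z)-5-{(2E,4E,6E,8E)-11-[(4R)-4-hydroxy-2,6,6-trimethylcyclohex-1-en-1-yl]-2,9-dimethylundeca-2,4,6,8-tetraen-10-yn-1-ylidene}-3-{(E)-2-[(1S,2S,4R)-1,2,4-trihydroxy-2,6,6-trimethylcyclohexyl]ethenyl}furan-2(5H)-one (CNP0163979.2) | CC1=C(C#C/C(C)=C/C=C/C=C/C=C(C)/C=C2C=C(/C=C/[C@]3(O)C(C)(C)C[C@@H](O)C[C@]3(C)O)C(=O)O/2)C(C)(C)C[C@H](O)C1 | target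

**Step count and risks**
Total steps: 11. Longest linear sequence: 6 steps (5 → 10 → 11 → 14 → 16 → 17 → 22).

Most likely to fail, step 11 (one-flask union). The risks are coupling of 9 at the α-bromide of 21, 6-endo closure to a pyranone, and erosion of polyene geometry. The fallback sets out from 9, 17 and 19 and comes back at 22; it moves the lactonisation to the very end as a separate silver-catalysed step on the complete seco acid. Acid 19 is esterified (EtOH, cat. H2SO4) to ethyl (2E)-2,3-dibromoprop-2-enoate F1. Sonogashira coupling of 9 at the β-bromide gives the bromo enynoate ester F2, which cannot lactonise. Stille coupling with 17 gives the seco ester F3, LiOH (THF/H2O) gives the seco acid F4, and AgNO3 (10 mol%, acetone, dark) closes the 5-exo-dig lactone to 22.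

Second, step 8 (directed epoxidation and hydration). The risks are incomplete facial control on the enyne, water attacking C6, and acid-induced rearrangement of the propargylic alcohol. The fallback sets out from 11 and comes back at 16; it replaces substrate-directed epoxidation of the enyne by reagent-controlled epoxidation of an allylic alcohol and adds the alkyne afterwards. Methoxycarbonylation of 11 (Pd(OAc)2, 1,3-bis(diphenylphosphino)propane, CO, MeOH, Et3N) gives the ester F5, and i-Bu2AlH gives the allylic alcohol diol F6. Sharpless epoxidation (Ti(OiPr)4, t-BuOOH, the diethyl tartrate enantiomer that oxidises the face syn to the ring hydroxyl, D-(−) by the usual mnemonic) gives the epoxy diol F7. Dilute aqueous acid opens F7 at C5, since C6 now carries only a hydroxymethyl group, to the tetraol F8. TEMPO/PhI(OAc)2 oxidises only the primary alcohol to the aldehyde F9, and Ohira–Bestmann homologation (dimethyl (1-diazo-2-oxopropyl)phosphonate, K2CO3, MeOH) returns to 16.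

Third, step 2 (double Wittig with glyoxal). The risks are Cannizzaro loss of glyoxal in base and E/Z mixtures; iodine equilibration is not an option because double bonds next to an alkyne drift to Z. The fallback sets out from 1 and comes back at 4; it builds the chain by two separate E-selective Horner–Wadsworth–Emmons reactions. PBr3 converts 1 into the allylic bromide F10, and Arbuzov reaction with P(OEt)3 gives the phosphonate F11. Olefination of 2,2-dimethoxyacetaldehyde with F11 (NaN(SiMe3)2, THF, −78 °C) gives the dienyne acetal F12, and aqueous acid gives the dienynal F13. A second olefination of F13 with F11 gives 4.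

Further compounds
F1 | step 11 | ethyl (2E)-2,3-dibromoprop-2-enoate | CCOC(=O)/C(Br)=C\Br
F2 | step 11 | ethyl (2E,6E,8E,10E,12E)-2-bromo-15-[(4R)-4-hydroxy-2,6,6-trimethylcyclohex-1-en-1-yl]-6,13-dimethylpentadeca-2,6,8,10,12-pentaene-4,14-diynoate | CC1=C(C#C/C(C)=C/C=C/C=C/C=C(C)/C#C/C=C(/Br)C(=O)OCC)C(C)(C)C[C@H](O)C1
F3 | step 11 | ethyl (2Z,6E,8E,10E,12E)-15-[(4R)-4-hydroxy-2,6,6-trimethylcyclohex-1-en-1-yl]-6,13-dimethyl-2-{(E)-2-[(1S,2S,4R)-1,2,4-trihydroxy-2,6,6-trimethylcyclohexyl]ethenyl}pentadeca-2,6,8,10,12-pentaene-4,14-diynoate | CC1=C(C#C/C(C)=C/C=C/C=C/C=C(C)/C#C/C=C(/C=C/[C@]2(O)C(C)(C)C[C@@H](O)C[C@]2(C)O)C(=O)OCC)C(C)(C)C[C@H](O)C1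
F4 | step 11 | (2Z,6E,8E,10E,12E)-15-[(4R)-4-hydroxy-2,6,6-trimethylcyclohex-1-en-1-yl]-6,13-dimethyl-2-{(E)-2-[(1S,2S,4R)-1,2,4-trihydroxy-2,6,6-trimethylcyclohexyl]ethenyl}pentadeca-2,6,8,10,12-pentaene-4,14-diynoic acid | CC1=C(C#C/C(C)=C/C=C/C=C/C=C(C)/C#C/C=C(/C=C/[C@]2(O)C(C)(C)C[C@@H](O)C[C@]2(C)O)C(O)=O)C(C)(C)C[C@H](O)C1
F5 | step 8 | methyl (4S)-4-(benzoyloxy)-2,6,6-trimethylcyclohex-1-ene-1-carboxylate | CC1=C(C(=O)OC)C(C)(C)C[C@@H](OC(=O)c2ccccc2)C1
F6 | step 8 | (1S)-4-(hydroxymethyl)-3,5,5-trimethylcyclohex-3-en-1-ol | CC1=C(CO)C(C)(C)C[C@@H](O)C1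
F7 | step 8 | (1R,3R,6R)-6-(hydroxymethyl)-1,5,5-trimethyl-7-oxabicyclo[4.1.0]heptan-3-ol | OC[C@]12C(C)(C)C[C@@H](O)C[C@@]1(C)O2
F8 | step 8 | (1R,2S,4R)-1-(hydroxymethyl)-2,6,6-trimethylcyclohexane-1,2,4-triol | OC[C@]1(O)C(C)(C)C[C@@H](O)C[C@]1(C)O
F9 | step 8 | (1S,2S,4R)-1,2,4-trihydroxy-2,6,6-trimethylcyclohexane-1-carbaldehyde | O=C[C@]1(O)C(C)(C)C[C@@H](O)C[C@]1(C)O
F10 | step 2 | (3E)-5-bromo-3-methylpent-3-en-1-yne | C#C/C(C)=C/CBr
F11 | step 2 | diethyl [(2E)-3-methylpent-2-en-4-yn-1-yl]phosphonate | C#C/C(C)=C/CP(=O)(OCC)OCC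
F12 | step 2 | (3E,5E)-7,7-dimethoxy-3-methylhepta-3,5-dien-1-yne | C#C/C(C)=C/C=C/C(OC)OC
F13 | step 2 | (2E,4E)-5-methylhepta-2,4-dien-6-ynal | C#C/C(C)=C/C=C/C=O
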